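Labels: indenone atoms C1–C7a with fused benzo ring B. Ring A is a1–a6, where a1 carries the diaryl ketone and a6 is bonded to C2. Ring C is the 2,6-dimethoxybenzoyl ring and ring D the 2,6-dimethoxyphenyl group on C3.
Retrosynthesis: once the two phenol protecting groups are removed, C2–a6 and C3–C3a are cut together. This leaves a ring A/ring C diazonium salt and the ynone ring B–C1(=O)–C2≡C3–ring D. Further cuts are C1–C2 (Weinreb amide + acetylide), a1–C(carbinol) (aryllithium + aldehyde) and a6–N (Curtius).
Enabling feature: C2 lies between the C1 carbonyl and C3, so in the ynone it is an open radical acceptor. The radical left on C3 is stabilised by ring D and sits at five-ring distance from C3a, the only unsubstituted carbon ortho to the acyl-bearing C7a of ring B.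
Rings A and B share one substitution pattern, so both halves come from 2-methoxy-5-(methoxymethoxy)-3-methylbenzoic acid, made from 3-methylsalicylic acid. Rings C and D both come from 2,6-dimethoxybenzaldehyde.
Forward order: all four benzene rings are bought and the two halves are built separately. The five-membered ring is the only ring formed, closed in the same operation that joins the halves, and deprotection ends the route.
Stereochemistry: the target has no stereocentre. The one carbinol centre met on the way is racemic and is erased by oxidation.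

Key step: step 13

Remark 1: the aryl–indenone axes (C2–a6 and C3–ring D) are taken as not configurationally fixed, in line with the stereo-free structure, so no atropisomer control is planned.
Remark 2: both phenols travel as MOM ethers. OMOM cooperates in the directed lithiation, whereas t-BuLi would itself metalate a benzylic OCH2. Its mild acidic removal also spares the methyl ethers ortho to the two carbonyl groups, which boron trihalides tend to cleave.

Step 1
Reactants: 1 3-methylsalicylic acid
Product: 2 methyl 2-methoxy-3-methylbenzoate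
Conditions: MeI (2.5 equiv), K2CO3, DMF, 40 °C
Reagents that add atoms: iodomethane, CI
Why: Double Williamson-type O-methylation (SN2 of carboxylate and phenoxide on MeI), with DMF and gentle heating overcoming the hydrogen-bonded, flanked phenol.

Step 2
Reactants: 2 methyl 2-methoxy-3-methylbenzoate
Product: 4 methyl 5-hydroxy-2-methoxy-3-methylbenzoate, via pinacol boronate 3 (not isolated)
Conditions: [Ir(OMe)(cod)]2 (cat.), 4,4'-di-tert-butyl-2,2'-bipyridine (cat.), B2pin2 (0.6 equiv), THF, 80 °C; then KHSO5 (as 2KHSO5·KHSO4·K2SO4), acetone/H2O, rt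
Reagents that add atoms: bis(pinacolato)diboron, CC1(C)OB(OC1(C)C)B1OC(C)(C)C(C)(C)O1 (boron group of 3); potassium peroxymonosulfate KHSO5, [K+].[O-]S(=O)(=O)OO (phenol oxygen of 4)
Why: Sterically governed iridium-catalysed aromatic C–H borylation should pick C5, the only C–H without an ortho neighbour in this 1,2,3-trisubstituted arene, and the boronate is oxidised to the phenol in the same flask (borylation–oxidation sequence).

Step 3
Reactants: 4 methyl 5-hydroxy-2-methoxy-3-methylbenzoate
Product: 5 methyl 2-methoxy-5-(methoxymethoxy)-3-methylbenzoate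
Conditions: MOMCl, i-Pr2NEt, CH2Cl2, 0 °C → rt
Reagents that add atoms: chloromethyl methyl ether, COCCl
Why: O-alkylation of the single free, unhindered phenol with an α-chloro ether (MOM protection) is routine, and the ester is inert.

Step 4
Reactants: 5 methyl 2-methoxy-5-(methoxymethoxy)-3-methylbenzoate
Product: 6 2-methoxy-5-(methoxymethoxy)-3-methylbenzoic acid
Conditions: LiOH, THF/MeOH/H2O, 50 °C; then 1 M HCl to pH 4, 0 °C
Reagents that add atoms: lithium hydroxide, [Li+].[OH-]
Why: Ester saponification leaves the MOM acetal and the aryl methyl ether untouched, and the cold, mild acidification keeps the acetal intact.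

Step 5
Reactants: 6 2-methoxy-5-(methoxymethoxy)-3-methylbenzoic acid
Product: 8 N,2-dimethoxy-5-(methoxymethoxy)-N,3-dimethylbenzamide, via acyl imidazolide 7 (not isolated)
Conditions: CDI, CH2Cl2, rt; then MeNH(OMe)·HCl, rt
Reagents that add atoms: 1,1'-carbonyldiimidazole, O=C(n1ccnc1)n1ccnc1 (imidazolyl group of 7); N,O-dimethylhydroxylamine hydrochloride, CNOC.Cl
Why: Amide coupling through the acyl imidazolide gives the Weinreb amide without strong acid or acid chloride formation, so the MOM ether is safe.

Step 6
Reactants: 9 2,6-dimethoxybenzaldehyde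
Product: 10 2-ethynyl-1,3-dimethoxybenzene
Conditions: dimethyl (1-diazo-2-oxopropyl)phosphonate, K2CO3, MeOH, rt
Reagents that add atoms: dimethyl (1-diazo-2-oxopropyl)phosphonate, CC(=O)C(=[N+]=[N-])P(=O)(OC)OC
Why: Ohira–Bestmann (Seyferth–Gilbert) homologation turns a non-enolisable aromatic aldehyde into the terminal alkyne in one operation under mild base.

Step 7
Reactants: 10 2-ethynyl-1,3-dimethoxybenzene; 8 N,2-dimethoxy-5-(methoxymethoxy)-N,3-dimethylbenzamide
Product: 12 3-(2,6-dimethoxyphenyl)-1-[2-methoxy-5-(methoxymethoxy)-3-methylphenyl]prop-2-yn-1-one, via lithium acetylide 11 (not isolated)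
Conditions: 10, n-BuLi, THF, −78 °C; then 8, −78 → 0 °C; AcOH, −78 °C
Reagents that add atoms: n-butyllithium, [Li]CCCC (lithium of 11; nothing remains in 12)
Why: In the Weinreb ketone synthesis with a lithium acetylide the chelated tetrahedral adduct blocks over-addition, and the cold acidic quench keeps the released amine from adding to the ynone.

Step 8
Reactants: 6 2-methoxy-5-(methoxymethoxy)-3-methylbenzoic acid
Product: 15 tert-butyl [2-methoxy-5-(methoxymethoxy)-3-methylphenyl]carbamate, via acyl azide 13 (not isolated), via isocyanate 14 (not isolated)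
Conditions: (PhO)2P(O)N3, Et3N, t-BuOH, reflux
Reagents that add atoms: diphenylphosphoryl azide, [N-]=[N+]=NP(=O)(Oc1ccccc1)Oc1ccccc1; tert-butanol, CC(C)(C)O
Why: The Curtius rearrangement of the acyl azide, with the isocyanate trapped by tert-butanol, puts nitrogen on the former carboxyl-bearing carbon (future a6) under basic conditions that the MOM ether tolerates.

Step 9
Reactants: 15 tert-butyl [2-methoxy-5-(methoxymethoxy)-3-methylphenyl]carbamate; 9 2,6-dimethoxybenzaldehyde
Product: 17 tert-butyl {2-[(2,6-dimethoxyphenyl)(hydroxy)methyl]-6-methoxy-3-(methoxymethoxy)-5-methylphenyl}carbamate (racemic), via dilithio carbamate 16 (not isolated)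
Conditions: t-BuLi (2.3 equiv), Et2O, −78 → −20 °C; then 9, THF, −78 °C; AcOH
Reagents that add atoms: tert-butyllithium, [Li]C(C)(C)C (lithium atoms of 16; nothing remains in 17)
Why: Directed ortho-metalation should occur at the carbon between the N-lithio carbamate and OMOM (cooperative 1,3-directing groups, the other ortho carbon being blocked by OMe); 1,2-addition to the non-enolisable aldehyde is the standard entry to tetra-ortho-substituted benzhydrols, the new carbinol centre is racemic and is erased in step 11, and any early closure to 18 is harmless.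

Step 10
Reactants: 17 tert-butyl {2-[(2,6-dimethoxyphenyl)(hydroxy)methyl]-6-methoxy-3-(methoxymethoxy)-5-methylphenyl}carbamate
Product: 19 [2-amino-3-methoxy-6-(methoxymethoxy)-4-methylphenyl](2,6-dimethoxyphenyl)methanol (racemic), via cyclic carbamate 18 (not isolated)
Conditions: KOH, EtOH/H2O, reflux
Reagents that add atoms: none
Why: Base-induced transcarbamoylation (the neighbouring alkoxide displaces tert-butoxide to give the benzoxazinone), then carbamate hydrolysis and decarboxylation, frees the aniline without any acid, so the MOM ether is kept.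

Step 11
Reactants: 19 [2-amino-3-methoxy-6-(methoxymethoxy)-4-methylphenyl](2,6-dimethoxyphenyl)methanol
Product: 20 [2-amino-3-methoxy-6-(methoxymethoxy)-4-methylphenyl](2,6-dimethoxyphenyl)methanone
Conditions: MnO2 (activated, excess), CH2Cl2, rt
Reagents that add atoms: none
Why: MnO2 oxidation of a doubly benzylic alcohol is the usual passage from 2-aminobenzhydrols to 2-aminobenzophenones and proceeds faster than attack on the aniline.

Step 12
Reactants: 20 [2-amino-3-methoxy-6-(methoxymethoxy)-4-methylphenyl](2,6-dimethoxyphenyl)methanone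
Product: 21 2-(2,6-dimethoxybenzoyl)-6-methoxy-3-(methoxymethoxy)-5-methylbenzenediazonium tetrafluoroborate
Conditions: NOBF4 (1.05 equiv), MeCN, −40 → −10 °C; then cold Et2O (precipitation), used at once
Reagents that add atoms: nitrosonium tetrafluoroborate, N#[O+].F[B-](F)(F)F
Why: Aprotic diazotisation with a nitrosonium salt suits weakly basic 2-acylanilines and releases only water, so no acid builds up to cleave the MOM ether, while cold handling suppresses ionic loss of N2.

Step 13
Reactants: 21 2-(2,6-dimethoxybenzoyl)-6-methoxy-3-(methoxymethoxy)-5-methylbenzenediazonium tetrafluoroborate; 12 3-(2,6-dimethoxyphenyl)-1-[2-methoxy-5-(methoxymethoxy)-3-methylphenyl]prop-2-yn-1-one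
Product: 22 2-[2-(2,6-dimethoxybenzoyl)-6-methoxy-3-(methoxymethoxy)-5-methylphenyl]-3-(2,6-dimethoxyphenyl)-7-methoxy-4-(methoxymethoxy)-6-methyl-1H-inden-1-one (acredinone A bis-MOM ether)
Conditions: 12 (3 equiv, excess recovered), Ru(bpy)3Cl2·6H2O (2 mol %), 2,6-di-tert-butylpyridine (1.2 equiv), degassed MeCN (concentrated in 12), blue LEDs (450 nm), 20 °C, slow addition of 21 in MeCN
Reagents that add atoms: none
Why: Proposed new method: photoexcited [Ru(bpy)3]2+ passes one electron to 21, N2 leaves, and the a6 σ-radical adds to C2 of 12; the linear vinyl radical left on C3 attacks C3a, the cyclohexadienyl radical is oxidised by [Ru(bpy)3]3+ (trivalent ruthenium) or by a further molecule of 21, and the hindered pyridine takes the C3a proton, so the indenone arises redox-neutrally. The closest known reaction types are the addition–cyclisation cascades of 1,3-diarylpropynones with sulfonyl, phosphoryl, trifluoromethyl and alkyl radicals, all giving 2-substituted 3-arylindenones, and the photoredox Meerwein-type arylation of alkynes with diazonium salts; new here is an aryl radical flanked by a methoxy and an aroyl group. The one ring closed is the five-membered ring C1–C2–C3–C3a–C7a, formed by intramolecular homolytic aromatic substitution (5-exo-trig when counted on the C3a–C4 π bond), and no stereocentre is created. Site selectivity of the addition rests on the two ortho methoxy groups of ring D, which screen C3, and on conjugation with ring D, which is open only to a radical on C3. Site selectivity of the closure rests on C3a being the only hydrogen-bearing carbon ortho to C7a, since an adduct at the methoxy-bearing C7 cannot rearomatise by proton loss. Pschorr closure onto ring C is slowed by methoxy groups on both of its ortho carbons, excess concentrated 12 with slow addition of 21 favours the bimolecular capture, and the base keeps HBF4 from cleaving the MOM ethers or turning the 2-methoxyaryl ynone into a chromone.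

Step 14
Reactants: 22 acredinone A bis-MOM ether
Product: 23 acredinone A, 2-[2-(2,6-dimethoxybenzoyl)-3-hydroxy-6-methoxy-5-methylphenyl]-3-(2,6-dimethoxyphenyl)-4-hydroxy-7-methoxy-6-methyl-1H-inden-1-one
Conditions: conc. HCl (cat.), MeOH/CH2Cl2, 45 °C
Reagents that add atoms: none
Why: Acid-catalysed acetal exchange with methanol (MOM cleavage) frees both phenols, while the six aryl methyl ethers, the diaryl ketone and the tetrasubstituted enone are inert to dilute acid.

Compound list
1 | 3-methylsalicylic acid | Cc1cccc(C(=O)O)c1O | starting material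
2 | methyl 2-methoxy-3-methylbenzoate | COC(=O)c1cccc(C)c1OC | intermediate
3 | methyl 2-methoxy-3-methyl-5-(4,4,5,5-tetramethyl-1,3,2-dioxaborolan-2-yl)benzoate | COC(=O)c1cc(B2OC(C)(C)C(C)(C)O2)cc(C)c1OC | intermediate
4 | methyl 5-hydroxy-2-methoxy-3-methylbenzoate | COC(=O)c1cc(O)cc(C)c1OC | intermediate
5 | methyl 2-methoxy-5-(methoxymethoxy)-3-methylbenzoate | COC(=O)c1cc(OCOC)cc(C)c1OC | intermediate
6 | 2-methoxy-5-(methoxymethoxy)-3-methylbenzoic acid | OC(=O)c1cc(OCOC)cc(C)c1OC | intermediate
7 | 1-[2-methoxy-5-(methoxymethoxy)-3-methylbenzoyl]imidazole | O=C(n1ccnc1)c1cc(OCOC)cc(C)c1OC | intermediate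
8 | N,2-dimethoxy-5-(methoxymethoxy)-N,3-dimethylbenzamide | CON(C)C(=O)c1cc(OCOC)cc(C)c1OC | intermediate
9 | 2,6-dimethoxybenzaldehyde | COc1cccc(OC)c1C=O | starting material
10 | 2-ethynyl-1,3-dimethoxybenzene | C#Cc1c(OC)cccc1OC | intermediate
11 | lithium (2,6-dimethoxyphenyl)acetylide | [Li]C#Cc1c(OC)cccc1OC | intermediate
12 | 3-(2,6-dimethoxyphenyl)-1-[2-methoxy-5-(methoxymethoxy)-3-methylphenyl]prop-2-yn-1-one | O=C(C#Cc1c(OC)cccc1OC)c1cc(OCOC)cc(C)c1OC | intermediate
13 | 2-methoxy-5-(methoxymethoxy)-3-methylbenzoyl azide | [N-]=[N+]=NC(=O)c1cc(OCOC)cc(C)c1OC | intermediate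
14 | 1-isocyanato-2-methoxy-5-(methoxymethoxy)-3-methylbenzene | O=C=Nc1cc(OCOC)cc(C)c1OC | intermediate
15 | tert-butyl [2-methoxy-5-(methoxymethoxy)-3-methylphenyl]carbamate | CC(C)(C)OC(=O)Nc1cc(OCOC)cc(C)c1OC | intermediate
16 | N,C6-dilithiated tert-butyl [2-methoxy-5-(methoxymethoxy)-3-methylphenyl]carbamate | [Li]N(C(=O)OC(C)(C)C)c1c([Li])c(OCOC)cc(C)c1OC | intermediate
17 | tert-butyl {2-[(2,6-dimethoxyphenyl)(hydroxy)methyl]-6-methoxy-3-(methoxymethoxy)-5-methylphenyl}carbamate (racemic) | CC(C)(C)OC(=O)Nc1c(C(O)c2c(OC)cccc2OC)c(OCOC)cc(C)c1OC | intermediate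
18 | 4-(2,6-dimethoxyphenyl)-8-methoxy-5-(methoxymethoxy)-7-methyl-1,4-dihydro-2H-3,1-benzoxazin-2-one (racemic) | O=C1Nc2c(OC)c(C)cc(OCOC)c2C(c2c(OC)cccc2OC)O1 | intermediate
19 | [2-amino-3-methoxy-6-(methoxymethoxy)-4-methylphenyl](2,6-dimethoxyphenyl)methanol (racemic) | Nc1c(C(O)c2c(OC)cccc2OC)c(OCOC)cc(C)c1OC | intermediate
20 | [2-amino-3-methoxy-6-(methoxymethoxy)-4-methylphenyl](2,6-dimethoxyphenyl)methanone | Nc1c(C(=O)c2c(OC)cccc2OC)c(OCOC)cc(C)c1OC | intermediate
21 | 2-(2,6-dimethoxybenzoyl)-6-methoxy-3-(methoxymethoxy)-5-methylbenzenediazonium tetrafluoroborate | N#[N+]c1c(OC)c(C)cc(OCOC)c1C(=O)c1c(OC)cccc1OC.F[B-](F)(F)F | intermediate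
22 | acredinone A bis(methoxymethyl) ether | O=C1C(c2c(OC)c(C)cc(OCOC)c2C(=O)c2c(OC)cccc2OC)=C(c2c(OC)cccc2OC)c2c(OCOC)cc(C)c(OC)c21 | intermediate
23 | acredinone A | COc1cccc(OC)c1C(=O)c1c(O)cc(C)c(OC)c1C1=C(c2c(OC)cccc2OC)c2c(O)cc(C)c(OC)c2C1=O | target

Total step count: 14.
Longest linear sequence: 11 steps (steps 1–4 and 8–14).

Steps most likely to fail

1. Step 13 (proposed new method).
- What may go wrong: capture of the crowded a6 radical by the internal alkyne may be too slow. Hydrogen abstraction or ipso attack on ring C could then outrun the cascade, as could, after addition, 1,5-hydrogen transfer from a ring D methoxy group to the C3 radical.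
- Fallback: known chemistry (Larock indenone annulation). It sets out from 21, 10 and 8 and returns at 22.
- Alkyne partner: salt 21 is treated with KI (MeCN/H2O, 0 °C → rt) to give (2,6-dimethoxyphenyl)[2-iodo-3-methoxy-6-(methoxymethoxy)-4-methylphenyl]methanone F1. Sonogashira coupling with alkyne 10 (PdCl2(PPh3)2, CuI, Et3N, 60 °C) should give (2,6-dimethoxyphenyl){2-[(2,6-dimethoxyphenyl)ethynyl]-3-methoxy-6-(methoxymethoxy)-4-methylphenyl}methanone F2.
- Aldehyde partner: Weinreb amide 8 is reduced with i-Bu2AlH (THF, −78 °C) to 2-methoxy-5-(methoxymethoxy)-3-methylbenzaldehyde F3. LiN(Me)CH2CH2NMe2 masks the formyl group as the lithium α-amino alkoxide F4. n-BuLi then metalates between the masked formyl group and OMOM to give the ring-lithiated α-amino alkoxide F5. I2 and aqueous work-up give 2-iodo-6-methoxy-3-(methoxymethoxy)-5-methylbenzaldehyde F6.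
- Annulation: F6 and F2 (Pd(OAc)2, NaOAc, n-Bu4NCl, DMF, 100 °C) form C3a–C3 by carbopalladation. C2–C1 forms by addition of the vinylpalladium to the aldehyde and β-hydride elimination, which delivers 22. The bulkier ring A, whose ketone can also bind palladium, should end next to the metal, that is on C2.

2. Step 9.
- What may go wrong: lithiation may be incomplete, and addition of the doubly flanked dianion to a doubly ortho-substituted aldehyde may be sluggish, with return of the protonated carbamate.
- Fallback: reversed polarity. It sets out from 15 and returns at 17.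
- Route: the dilithio species 16 is trapped with the small electrophile DMF to give tert-butyl [2-formyl-6-methoxy-3-(methoxymethoxy)-5-methylphenyl]carbamate F7. Commercial 1,3-dimethoxybenzene is lithiated at C2 (n-BuLi, THF, 0 °C) to 2,6-dimethoxyphenyllithium F8. Two equivalents of F8 first deprotonate the carbamate N–H and then add to the aldehyde of F7 (THF, −78 °C) to give 17.

3. Step 10.
- What may go wrong: the sequence may stall at the cyclic carbamate, because hydroxide attack on the crowded carbonyl is slow, and forcing conditions may erode the material.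
- Fallback: oxidation before deprotection. It sets out from 17 and returns at 20, bypassing 18, 19 and step 11.
- Route: Dess–Martin periodinane (NaHCO3, CH2Cl2) oxidises the carbinol while the nitrogen is still protected, giving tert-butyl [2-(2,6-dimethoxybenzoyl)-6-methoxy-3-(methoxymethoxy)-5-methylphenyl]carbamate F9. TFA/CH2Cl2/H2O removes both Boc and MOM to give (2-amino-6-hydroxy-3-methoxy-4-methylphenyl)(2,6-dimethoxyphenyl)methanone F10. Selective O-alkylation of the phenoxide (MOMCl, K2CO3, acetone) restores the MOM ether and gives 20.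

Further compounds
F1 | step 13 | (2,6-dimethoxyphenyl)[2-iodo-3-methoxy-6-(methoxymethoxy)-4-methylphenyl]methanone | COc1cccc(OC)c1C(=O)c1c(OCOC)cc(C)c(OC)c1I
F2 | step 13 | (2,6-dimethoxyphenyl){2-[(2,6-dimethoxyphenyl)ethynyl]-3-methoxy-6-(methoxymethoxy)-4-methylphenyl}methanone | COc1cccc(OC)c1C(=O)c1c(OCOC)cc(C)c(OC)c1C#Cc1c(OC)cccc1OC
F3 | step 13 | 2-methoxy-5-(methoxymethoxy)-3-methylbenzaldehyde | O=Cc1cc(OCOC)cc(C)c1OC
F4 | step 13 | lithium α-amino alkoxide of F3 with N,N,N'-trimethylethylenediamine | [Li]OC(N(C)CCN(C)C)c1cc(OCOC)cc(C)c1OC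
F5 | step 13 | ring-lithiated α-amino alkoxide | [Li]OC(N(C)CCN(C)C)c1c([Li])c(OCOC)cc(C)c1OC
F6 | step 13 | 2-iodo-6-methoxy-3-(methoxymethoxy)-5-methylbenzaldehyde | O=Cc1c(I)c(OCOC)cc(C)c1OC
F7 | step 9 | tert-butyl [2-formyl-6-methoxy-3-(methoxymethoxy)-5-methylphenyl]carbamate | CC(C)(C)OC(=O)Nc1c(C=O)c(OCOC)cc(C)c1OC
F8 | step 9 | 2,6-dimethoxyphenyllithium | [Li]c1c(OC)cccc1OC
F9 | step 10 | tert-butyl [2-(2,6-dimethoxybenzoyl)-6-methoxy-3-(methoxymethoxy)-5-methylphenyl]carbamate | CC(C)(C)OC(=O)Nc1c(C(=O)c2c(OC)cccc2OC)c(OCOC)cc(C)c1OC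
F10 | step 10 | (2-amino-6-hydroxy-3-methoxy-4-methylphenyl)(2,6-dimethoxyphenyl)methanone | Nc1c(C(=O)c2c(OC)cccc2OC)c(O)cc(C)c1OC
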